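Assumption (one remark on the chemistry): the D-fructose-derived Shi ketone is taken to give the (6R)-epoxide of 1, and the enantiomer of the chiral copper–carbene catalyst is chosen so that 17 has the S configuration. Atom numbers are those defined in the analysis.

## Analysis of the target

The target 44 (C30H50O) is a pentacyclic ether. Ring A is a seven-membered carbocycle (C1–C5, C9, C10) bridged by an oxygen between C3 and C10, so it contains an oxolane and an oxane (an 8-oxabicyclo[3.2.1]octane); ring B is a cyclopentane (C5–C9); rings C (C8, C9, C11–C14) and D (C13–C18) are cyclohexanes; C17 carries a 4-methylpent-3-enyl chain (C19–C22 and two methyls). There are eight stereocentres (C3, C5, C8, C9, C10, C13, C14, C17) and six fully substituted sp3 carbons (C4, C9, C10, C13, C14, C17), arranged as the contiguous array C4–C5–C9–C10 and the vicinal pair C13–C14. C11 on C9 is axial on the oxane chair and anti to the C1–C2 bridge; H5 is trans to C11 (oxane and ring B trans-fused); H8 is cis to C10 (rings B and C cis-fused); the methyls on C13 and C14 are anti (rings C and D trans-fused); on C17 the methyl is cis to the C14 methyl and the chain cis to the C13 methyl. The only functional groups are the bridging ether, which tolerates base and reduction but not strong Lewis acid, and the trisubstituted alkene, which is sensitive to acid, hydrogenation and hydrogen-atom transfer. The difficulty is congestion and the lack of handles: every ring fusion carries a quaternary carbon and no heteroatom sits near rings B, C and D. The strategy rests on C13 and C14, the carbons shared by rings C and D. They are adjacent quaternary centres with anti methyls, and C14 is bonded to C8 of ring B, so a carbonyl at C7 makes C14 the β-carbon of a C8=C14 enone and lets a radical form the C13–C14 bond.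

## Retrosynthetic reasoning

Side chain. The C21=C22 alkene of 44 is cut by olefination back to aldehyde 43, which comes from alcohol 42 and its silyl ether 41. The alkene is made last because it would be a second hydrogen-atom acceptor in the key step and would not survive the later alkene reduction. The chain is carried as a silyloxypropyl group from 14.

Ring C. The C11–C12 bond of 41 is cut (diene 40, dialdehyde 39). It is the only ring C bond between two methylene carbons. Cutting it leaves C11 and C12 as one-carbon oxygenated arms on the quaternary carbons C9 and C13, so neither aldehyde of 39 can enolize. The same oxygens serve earlier as the only handles on the core (12) and on the hydrogen-atom acceptor alkene (25). The forward reaction must join two neopentyl aldehydes into a cyclohexene and then saturate it.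

C7 oxygen. Diol 38 comes from 37, whose C6=C7 alkene comes from enol triflate 36 and ketone 34. The C7 carbonyl is needed only to activate C14, so it is removed directly after the key step. Enolization can only go toward C6, because H8 lies between two quaternary carbons. The resulting alkene is saturated together with the ring C alkene.

Key disconnection. The C13–C14 bond of 34 is cut to give 33, an alkylidene cyclopentanone with a tethered 1,1-disubstituted alkene. Cutting here creates both quaternary centres from two sp2 carbons in one step. A cut at C8–C14 or C12–C13 would need a nucleophile or electrophile at a neopentyl quaternary carbon. The forward reaction has to place a hydrogen atom on the terminal CH2, close ring D 6-exo on one enone face, and protonate C8.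

Enone 33. The C14–methyl bond is cut by cross-coupling back to the Z enol triflate 32 of diketone 30, and the C8–C14 bond by an aldol back to enone 12 and aldehyde 25 (adduct 27, reduced to 29). The C5=C6 alkene of 12 is kept through the aldol on purpose: in 12 only C8 can be enolized, whereas a saturated cyclopentanone would react at C6 as well. The alkene is then reduced (27 to 29), which sets C5.

Core 12. Three bonds (C5–C9, C8–C7, C7–C6) are cut in a carbonylative enyne cyclization back to enyne 10. This gives ring B, the oxane and quaternary C9 in one step, with C9 fixed by the ring fusion.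

Enyne 10. The C9=C8 methylene comes from ketone 8, the alkyne on quaternary C4 from the tertiary alcohol of 6 by a radical substitution (via 7), and the oxygenated C11 from the vinyl group of 3 (via 4 and 5). Oxolane 3 comes from 1: C10 is taken from the chiral pool and C3 is set by a reagent-controlled epoxidation (2).

Chain 25. The 2-(alkoxymethyl)allyl unit is built from the ester of 21 (via 22, 23, 24). Compound 21 comes from ring cleavage of cyclohexanone 17 through silyl enol ether 19. The six ring carbons of 17 are those of ring D: the ring is opened between the later C13 and C14 so that the two carbons can be differentiated, and the key step closes the same bond again. C17 is set by asymmetric conjugate addition of the reagent from 14 (made from 13) to 15.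

## Alternatives that were turned down

Alternative 1: Photochemical dienone rearrangement. The disconnection cuts C5–C9 and C10–O and restores C5–C10, which turns ring B back into a six-membered cross-conjugated dienone and ring A into a cyclohexanol. In the forward step, irradiation near 350 nm in acid bonds C5 to C9 through a bicyclo[3.1.0]hexenone, the C5–C10 bond opens and the C3 hydroxyl traps C10, giving enone A1. In its favour, one step would make the cyclopentane, the seven-membered ring, the ether and quaternary C9 from an all-six-membered tetracycle; for the A/B half this is more step-economical than the nine steps to 12 used here. Against it, the substrate must already hold rings C and D with the C13–C14 pair, so the hardest bond is only moved upstream. The excited dienone can also open the other cyclopropane bonds (phenols, lumiketones), and the side-chain alkene is exposed to light and acid. A1 still needs removal of a methoxy group and a ketone and a reduction of C5=C6 that must set C5. The chosen strategy gives up that economy, but fixes C3 and C10 from the chiral pool and makes C13–C14 by a ground-state radical whose regiochemistry the tether dictates.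

Alternative 2: Pauson–Khand closure of rings B and A. The disconnection cuts C5–C9, C8–C7 and C7–C6, leading back to an oxolane that carries an alkyne and a 1,1-disubstituted alkene. In the forward step Co2(CO)8 joins alkyne, alkene and CO to give enone A2. In its favour are three bonds, two rings and quaternary C9 from a chiral-pool oxolane, with C9 controlled by the ring fusion. On these points it is as strong as anything in the chosen route, and the chosen route in fact uses this closure (step 9; 12 is the methoxymethyl analogue of A2). As the strategy-defining step, however, it says nothing about rings C and D: from A2 the chain must still be attached at C8 and the C13–C14 pair made. The two plans are complementary; the chosen one keeps this closure as a supporting step and places the strategic risk at C13–C14.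

Alternative 3: Cationic ring C closure with ring A enlargement. The disconnection cuts C8–C14, returns C5 from C9 to C10 and opens the ether. In the forward step SnCl4 ionizes a tertiary C14 alcohol, the C8=C9 alkene attacks to form C8–C14, C5 migrates to the C9 cation and the C3 hydroxyl captures C10, giving A3. In its favour, one operation makes ring C, the seven-membered ring, the ether and four stereocentres, and no ketone has to be removed afterwards; in bonds per step it is stronger than the chosen route. Against it, the C14 cation sits next to quaternary C13 (methyl shift, elimination), and the 1,2-shift must select C5 over C1, C11 and methyl. C8, C9 and C10 depend on the conformations of a flexible cation, the side-chain alkene of A3 is itself a nucleophile under SnCl4, and ring B is still open in A3. The chosen radical closure has no rearrangement channel and controls C14 through one alkene geometry and one face.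

Key step: step 23

Step 1
Reactants: 1 (R)-linalool
Product: 3 2-[(2S,5R)-5-ethenyl-5-methyloxolan-2-yl]propan-2-ol (cis-furanoid linalool oxide), via (3R,6R)-6,7-epoxylinalool 2 (not isolated)
Conditions: D-fructose-derived Shi ketone (30 mol%), Oxone, K2CO3, Bu4NHSO4, MeCN/dimethoxymethane/aq. borate buffer, 0 °C; then CSA (cat.), CH2Cl2, 0 °C
Reagents that add atoms: Oxone (potassium peroxymonosulfate), [K+].[O-]S(=O)(=O)OO
Why: Shi asymmetric epoxidation is reagent-controlled and selects the trisubstituted alkene over the vinyl group, setting the later C3; acid-catalysed 5-exo opening by the tertiary hydroxyl with inversion should give the oxolane with the vinyl and hydroxypropyl groups cis. C10 is taken unchanged from 1.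

Step 2
Reactants: 3 cis-furanoid linalool oxide
Product: 4 1-[(2R,5S)-5-(2-hydroxypropan-2-yl)-2-methyloxolan-2-yl]ethane-1,2-diol (both C9 epimers)
Conditions: OsO4 (2 mol%), NMO, acetone/H2O, rt
Reagents that add atoms: N-methylmorpholine N-oxide, C[N+]1([O-])CCOCC1; water, O
Why: Catalytic OsO4 dihydroxylation of the only alkene; the new carbinol centre is removed again in step 4.

Step 3
Reactants: 4 triol
Product: 5 1-[(2R,5S)-5-(2-hydroxypropan-2-yl)-2-methyloxolan-2-yl]-2-(methoxymethoxy)ethan-1-ol (both C9 epimers)
Conditions: MOMCl (1.05 equiv), i-Pr2NEt, CH2Cl2, 0 °C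
Reagents that add atoms: chloromethyl methyl ether, COCCl
Why: Alkylation of the primary hydroxyl as its methoxymethyl ether is much faster than at the neopentyl secondary or the tertiary hydroxyl.

Step 4
Reactants: 5 primary methoxymethyl ether
Product: 6 1-[(2R,5S)-5-(2-hydroxypropan-2-yl)-2-methyloxolan-2-yl]-2-(methoxymethoxy)ethan-1-one
Conditions: Dess–Martin periodinane, NaHCO3, CH2Cl2, rt
Reagents that add atoms: none
Why: Dess–Martin oxidation of the secondary alcohol to the C9 ketone; the tertiary alcohol cannot be oxidized.

Step 5
Reactants: 6 hydroxy ketone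
Product: 7 N-phthalimidoyl oxalate of the tertiary alcohol of 6
Conditions: (COCl)2, N-hydroxyphthalimide, THF, −78 °C to rt; then 6, Et3N, DMAP (cat.), 0 °C; used crude
Reagents that add atoms: oxalyl chloride, O=C(Cl)C(Cl)=O; N-hydroxyphthalimide, O=C1N(O)C(=O)c2ccccc12
Why: DMAP-catalysed acylation of the tertiary alcohol by the acid chloride gives the redox-active oxalate that serves as precursor of the tertiary C4 radical.

Step 6
Reactants: 7 N-phthalimidoyl oxalate
Product: 8 1-[(2R,5S)-2-methyl-5-[2-methyl-4-(triisopropylsilyl)but-3-yn-2-yl]oxolan-2-yl]-2-(methoxymethoxy)ethan-1-one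
Conditions: Ru(bpy)3(PF6)2 (2 mol%), Hantzsch ester, i-Pr2NEt, [(triisopropylsilyl)ethynyl] phenyl sulfone (2 equiv), CH2Cl2, blue LEDs, rt
Reagents that add atoms: [(triisopropylsilyl)ethynyl] phenyl sulfone, CC(C)[Si](C#CS(=O)(=O)c1ccccc1)(C(C)C)C(C)C
Why: Photoredox deoxygenative radical alkynylation: reduction of the oxalate releases phthalimide and two CO2 and leaves the tertiary C4 radical, which adds to the sulfone-bearing alkyne carbon and expels PhSO2. A radical avoids the oxygen-bridged cation that ionization next to the ring oxygen would give, and the step is run on the ketone so that no alkene is within reach of the radical.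

Step 7
Reactants: 8 silylalkynyl ketone
Product: 9 (2R,5S)-2-[3-(methoxymethoxy)prop-1-en-2-yl]-2-methyl-5-[2-methyl-4-(triisopropylsilyl)but-3-yn-2-yl]oxolane
Conditions: Ph3PCH3Br, KHMDS, THF, 0 °C to 50 °C
Reagents that add atoms: methyltriphenylphosphonium bromide, C[P+](c1ccccc1)(c1ccccc1)c1ccccc1.[Br-]
Why: Wittig methylenation of the hindered ketone installs C8 as the CH2 of the 1,1-disubstituted alkene.

Step 8
Reactants: 9 silylalkyne
Product: 10 (2R,5S)-2-[3-(methoxymethoxy)prop-1-en-2-yl]-2-methyl-5-(2-methylbut-3-yn-2-yl)oxolane
Conditions: TBAF, THF, 0 °C to rt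
Reagents that add atoms: none
Why: Fluoride cleaves the alkynyl C–Si bond; the methoxymethyl ether is not affected.

Step 9
Reactants: 10 enyne
Product: 12 ring A/B tricyclic enone (C7 ketone; C5=C6; C9 bearing C11H2OMOM anti to the C1–C2 bridge), via Co2(CO)6–alkyne complex 11 (not isolated)
Conditions: Co2(CO)8 (1.1 equiv), CH2Cl2, rt; then NMO (8 equiv), 0 °C to rt
Reagents that add atoms: Co2(CO)8, O=C=[Co](=C=O)(=C=O)(=C=O)[Co](=C=O)(=C=O)(=C=O)=C=O
Why: Intramolecular Pauson–Khand reaction forms C5–C9, C8–C7 and C7–C6; the gem-dimethyl group and the cis-oxolane hold alkyne and alkene together. C9 is set by the ring fusion: in the cyclopentenone C8 must lie in the enone plane, i.e. equatorial on the oxane chair, which leaves C11 axial and anti to the C1–C2 bridge.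

Step 10
Reactants: 13 3-bromopropan-1-ol
Product: 14 (3-bromopropoxy)triisopropylsilane
Conditions: TIPSCl, imidazole, DMF, rt
Reagents that add atoms: chlorotriisopropylsilane, CC(C)[Si](Cl)(C(C)C)C(C)C
Why: Imidazole-promoted silylation of the primary alcohol; the triisopropylsilyl ether is chosen because it survives dissolving-metal reduction and Lewis acid–thiol conditions later.

Step 11
Reactants: 14 (3-bromopropoxy)triisopropylsilane and 15 3-methylcyclohex-2-en-1-one
Product: 17 (S)-3-methyl-3-[3-(triisopropylsilyloxy)propyl]cyclohexan-1-one, via Grignard reagent 16 (not isolated)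
Conditions: Mg, Et2O; then Cu(OTf)2 (3 mol%), chiral C2-symmetric imidazolinium chloride (carbene precursor, 4 mol%), 15, Et2O, 0 °C; aq. NH4Cl
Reagents that add atoms: none
Why: Copper-catalysed asymmetric conjugate addition of the Grignard reagent to the β,β-disubstituted enone creates the C17 quaternary centre; the chiral carbene–copper catalyst selects the enone face. Any minor enantiomer becomes a separable diastereomer after step 18.

Step 12
Reactants: 17 (S)-ketone
Product: 19 trimethylsilyl enol ether of 17 with the C1=C6 double bond (C17 as in 17), via lithium enolate 18 (not isolated)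
Conditions: LDA, THF, −78 °C; TMSCl, Et3N, −78 °C to 0 °C
Reagents that add atoms: chlorotrimethylsilane, C[Si](C)(C)Cl
Why: Kinetic deprotonation occurs at C6 of the cyclohexanone, away from the quaternary carbon whose axial substituent shields the C2 hydrogens; O-silylation fixes this regiochemistry.

Step 13
Reactants: 19 silyl enol ether
Product: 21 methyl 6,6-dimethoxy-3-methyl-3-[3-(triisopropylsilyloxy)propyl]hexanoate (C17 as in 17), via aldehyde acid 20 (not isolated)
Conditions: O3, CH2Cl2/MeOH, −78 °C; Me2S; then HC(OMe)3, MeOH, CSA (cat.), rt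
Reagents that add atoms: ozone, [O-][O+]=O; trimethyl orthoformate, COC(OC)OC; methanol, CO
Why: Ozonolysis of the silyl enol ether cleaves the ring bond that is the later C13–C14 into a carboxylic acid (C13) and an aldehyde (C14). Acid-catalysed orthoformate treatment then esterifies the acid and protects the aldehyde as its dimethyl acetal in the same flask.

Step 14
Reactants: 21 acetal ester
Product: 22 N-methoxy-N-methyl amide of 21
Conditions: MeNH(OMe)·HCl, i-PrMgCl, THF, −20 °C to 0 °C
Reagents that add atoms: N,O-dimethylhydroxylamine hydrochloride, CNOC.Cl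
Why: Direct aminolysis of the ester by the magnesium amide gives the Weinreb amide.

Step 15
Reactants: 22 Weinreb amide
Product: 23 7,7-dimethoxy-1-(methoxymethoxy)-4-methyl-4-[3-(triisopropylsilyloxy)propyl]heptan-2-one (C17 as in 17)
Conditions: Bu3SnCH2OCH2OMe, n-BuLi, THF, −78 °C; then 22
Reagents that add atoms: tributyl[(methoxymethoxy)methyl]stannane, CCCC[Sn](CCCC)(CCCC)COCOC
Why: Tin–lithium exchange gives the α-alkoxy organolithium, which adds once to the Weinreb amide through the chelated tetrahedral intermediate; this brings in C12 with its oxygen.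

Step 16
Reactants: 23 α-alkoxy ketone
Product: 24 7,7-dimethoxy-2-[(methoxymethoxy)methyl]-4-methyl-4-[3-(triisopropylsilyloxy)propyl]hept-1-ene (C17 as in 17)
Conditions: Ph3PCH3Br, KHMDS, THF, 0 °C to rt
Reagents that add atoms: methyltriphenylphosphonium bromide, C[P+](c1ccccc1)(c1ccccc1)c1ccccc1.[Br-]
Why: Wittig methylenation gives the 1,1-disubstituted alkene that will accept the hydrogen atom in the key step.

Step 17
Reactants: 24 acetal alkene
Product: 25 6-[(methoxymethoxy)methyl]-4-methyl-4-[3-(triisopropylsilyloxy)propyl]hept-6-enal (C17 as in 17)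
Conditions: PPTS (cat.), acetone/H2O, 50 °C
Reagents that add atoms: water, O
Why: Mild acid hydrolysis of the dimethyl acetal; methoxymethyl and triisopropylsilyl ethers are stable to pyridinium tosylate.

Step 18
Reactants: 12 tricyclic enone and 25 chain aldehyde
Product: 27 aldol adduct (C8 of 12 bonded to the carbinol carbon C14; both new centres as mixtures), via lithium dienolate 26 (not isolated)
Conditions: LDA, THF, −78 °C; then 25; aq. NH4Cl at −78 °C
Reagents that add atoms: none
Why: In 12 only C8 can be deprotonated (C4 is quaternary, so there is no γ-hydrogen), so LDA gives one cross-conjugated enolate and the aldol addition forms C8–C14 regiospecifically. The two carbinol-derived centres disappear in steps 20 and 21.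

Step 19
Reactants: 27 aldol adduct
Product: 29 saturated β-hydroxy ketone (H5 trans to C11; C8 and C14 as mixtures), via lithium enolate alkoxide 28 (not isolated)
Conditions: Li (2.5 equiv), NH3(l)/THF, −78 °C, 10 min; isoprene, then solid NH4Cl
Reagents that add atoms: none
Why: Dissolving-metal conjugate reduction of the enone; the β-carbon C5 is protonated axially on the oxane chair, which should give the thermodynamically favoured trans fusion because the cis isomer would force C6 under the C1–C2 bridge. The aldol hydroxyl is carried as its alkoxide, the ketone is protected as its enolate, and the isolated alkene, acetal ethers and silyl ether are not reduced during brief exposure at −78 °C.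

Step 20
Reactants: 29 β-hydroxy ketone
Product: 30 1,3-diketone (C7 and C14 carbonyls; C8 as a mixture and enol forms)
Conditions: Dess–Martin periodinane, NaHCO3, CH2Cl2, 0 °C to rt
Reagents that add atoms: none
Why: Dess–Martin oxidation of the secondary alcohol gives the 2-acylcyclopentanone.

Step 21
Reactants: 30 1,3-diketone
Product: 32 (Z)-enol triflate at C14 (C8=C14; triflate syn to the C7 carbonyl), via lithium enolate 31 (not isolated)
Conditions: LiHMDS, THF, −78 °C; 2-[N,N-bis(trifluoromethylsulfonyl)amino]-5-chloropyridine, −78 °C to 0 °C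
Reagents that add atoms: 2-[N,N-bis(trifluoromethylsulfonyl)amino]-5-chloropyridine, FC(F)(F)S(=O)(=O)N(c1ccc(Cl)cn1)S(=O)(=O)C(F)(F)F
Why: The lithium enolate of the 2-acylcyclopentanone is a six-membered chelate. O-Sulfonylation at the exocyclic oxygen keeps the ring carbonyl and a double bond exocyclic to the five-membered ring, the arrangement such diketones prefer in their enols, whereas the ring triflate would twist the acyl group out of conjugation against quaternary C9. The chelate places the triflate syn to C7=O and the chain syn to C9.

Step 22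
Reactants: 32 (Z)-enol triflate
Product: 33 key-step precursor: (E)-alkylidene cyclopentanone (C14 methyl cis to the C7 carbonyl; chain cis to C9)
Conditions: Me2Zn, Pd(PPh3)4 (5 mol%), THF, 0 °C to rt
Reagents that add atoms: dimethylzinc, C[Zn]C
Why: Negishi cross-coupling: oxidative addition of zerovalent palladium into the vinylogous triflate, methyl transfer from zinc and reductive elimination all occur with retention, so the methyl takes the place of the triflate cis to the carbonyl.

Step 23
Reactants: 33 (E)-alkylidene cyclopentanone
Product: 34 ring A/B/D tetracyclic ketone (C13 and C14 quaternary with anti methyls; H8 cis to C10; C7 ketone)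
Conditions: Fe(acac)3 (50 mol%), PhSiH3 (3 equiv), EtOH/ethylene glycol (5:1), 0.01 M, 60 °C
Reagents that add atoms: none
Why: The iron hydride formed from Fe(acac)3 and PhSiH3 transfers a hydrogen atom to the terminal CH2 of the electron-rich 1,1-disubstituted alkene, which becomes the C13 methyl and leaves a nucleophilic tertiary radical at C13. This radical adds 6-exo-trig to C14, the β-carbon of the C8=C14 enone, forming C13–C14 and ring D; the α-keto radical at C8 is reduced by divalent iron to the enolate and protonated by ethanol, which returns trivalent iron. The closest known reaction type is the iron-hydride hydrogen-atom-transfer reductive coupling of unactivated olefins with enones, which forms quaternary and vicinal quaternary carbons. C14 is set by the E geometry of 33 together with attack on the enone face that carries C11, anti to bridgehead C10 whose methyl and C1 shield the other face. C13 is set relative to C14 by a chair transition state with C8 and C12 equatorial and both methyls axial and anti; C17 contributes little, because either chair puts one of its two similar groups axial. C8 is set by protonation from the C10 face, anti to ring D, which is also the thermodynamic epimer (C14 cis to the smaller C11 arm) and can be secured by base equilibration. The selectivities needed are hydrogen-atom transfer to the alkene and not to the electron-poor enone, and ring closure faster than reduction of the radical; the polarity match, the six-membered tether and high dilution serve these.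

Step 24
Reactants: 34 tetracyclic ketone
Product: 36 enol triflate with the C6=C7 double bond, via potassium enolate 35 (not isolated)
Conditions: KHMDS, THF, −78 °C; PhNTf2, −78 °C to 0 °C
Reagents that add atoms: N-phenylbis(trifluoromethanesulfonimide), FC(F)(F)S(=O)(=O)N(c1ccccc1)S(=O)(=O)C(F)(F)F
Why: Kinetic deprotonation can only occur at C6, because H8 lies between the quaternary carbons C9 and C14; O-triflation fixes the enolate and C8 is not touched.

Step 25
Reactants: 36 enol triflate
Product: 37 C6=C7 alkene (C7 oxygen removed)
Conditions: Pd(OAc)2 (5 mol%), PPh3, HCO2H, Bu3N, DMF, 60 °C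
Reagents that add atoms: none
Why: Palladium-catalysed formate reduction of the enol triflate (oxidative addition, formate exchange, decarboxylation, reductive elimination) replaces the triflate by hydrogen.

Step 26
Reactants: 37 bis(methoxymethyl) ether
Product: 38 diol (C11 and C12 hydroxymethyl groups)
Conditions: ZnBr2, n-PrSH, CH2Cl2, 0 °C to rt
Reagents that add atoms: none
Why: Lewis acid–thiol cleavage removes both methoxymethyl acetals; the triisopropylsilyl ether and the bridging ether are not expected to react under these conditions.

Step 27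
Reactants: 38 diol
Product: 39 dialdehyde (C11 and C12 formyl groups on C9 and C13)
Conditions: Dess–Martin periodinane (3 equiv), NaHCO3, CH2Cl2, rt
Reagents that add atoms: none
Why: Dess–Martin oxidation of both neopentyl alcohols; neither aldehyde has an α-hydrogen, so no epimerization or aldol reaction can follow.

Step 28
Reactants: 39 dialdehyde
Product: 40 pentacyclic diene (C11=C12 in ring C; C6=C7 in ring B)
Conditions: TiCl3(DME)1.5, Zn–Cu couple, DME, reflux; slow addition of 39
Reagents that add atoms: none
Why: Intramolecular McMurry coupling of the 1,6-dialdehyde on low-valent titanium (pinacolate, then deoxygenation) closes ring C as the cyclohexene; slow addition favours ring closure over intermolecular coupling.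

Step 29
Reactants: 40 pentacyclic diene
Product: 41 saturated pentacyclic triisopropylsilyl ether
Conditions: TsNHNH2 (excess, in portions), NaOAc, DME/H2O, reflux
Reagents that add atoms: none
Why: Diimide transfers H2 to both disubstituted ring alkenes without migrating the double bonds, so C5 and C8 keep their configuration; no new stereocentre forms.

Step 30
Reactants: 41 silyl ether
Product: 42 primary alcohol (3-hydroxypropyl on C17)
Conditions: TBAF, THF, rt
Reagents that add atoms: none
Why: Fluoride cleaves the triisopropylsilyl ether.

Step 31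
Reactants: 42 primary alcohol
Product: 43 aldehyde (3-oxopropyl on C17)
Conditions: Dess–Martin periodinane, NaHCO3, CH2Cl2, rt
Reagents that add atoms: none
Why: Dess–Martin oxidation of the primary alcohol to the aldehyde.

Step 32
Reactants: 43 aldehyde
Product: 44 target compound CNP0284367.1
Conditions: i-PrPPh3I, n-BuLi, THF, 0 °C; then 43, 0 °C to rt
Reagents that add atoms: isopropyltriphenylphosphonium iodide, CC(C)[P+](c1ccccc1)(c1ccccc1)c1ccccc1.[I-]
Why: Wittig olefination with the isopropylidene ylide installs the trisubstituted alkene, which has no geometry to control.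

Compound list

1 | (R)-linalool | C=C[C@](C)(O)CCC=C(C)C | starting material
2 | (3R,6R)-6,7-epoxy-3,7-dimethyloct-1-en-3-ol | C=C[C@](C)(O)CC[C@H]1OC1(C)C | intermediate
3 | 2-[(2S,5R)-5-ethenyl-5-methyloxolan-2-yl]propan-2-ol (cis-furanoid linalool oxide) | C=C[C@@]1(C)CC[C@H](O1)C(C)(C)O | intermediate
4 | 1-[(2R,5S)-5-(2-hydroxypropan-2-yl)-2-methyloxolan-2-yl]ethane-1,2-diol, both C9 epimers | OCC(O)[C@@]1(C)CC[C@H](O1)C(C)(C)O | intermediate
5 | 1-[(2R,5S)-5-(2-hydroxypropan-2-yl)-2-methyloxolan-2-yl]-2-(methoxymethoxy)ethan-1-ol, both C9 epimers | COCOCC(O)[C@@]1(C)CC[C@H](O1)C(C)(C)O | intermediate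
6 | 1-[(2R,5S)-5-(2-hydroxypropan-2-yl)-2-methyloxolan-2-yl]-2-(methoxymethoxy)ethan-1-one | COCOCC(=O)[C@@]1(C)CC[C@H](O1)C(C)(C)O | intermediate
7 | N-phthalimidoyl oxalate of the tertiary alcohol of 6 | COCOCC(=O)[C@@]1(C)CC[C@H](O1)C(C)(C)OC(=O)C(=O)ON1C(=O)c2ccccc2C1=O | intermediate
8 | 1-[(2R,5S)-2-methyl-5-[2-methyl-4-(triisopropylsilyl)but-3-yn-2-yl]oxolan-2-yl]-2-(methoxymethoxy)ethan-1-one | COCOCC(=O)[C@@]1(C)CC[C@H](O1)C(C)(C)C#C[Si](C(C)C)(C(C)C)C(C)C | intermediate
9 | (2R,5S)-2-[3-(methoxymethoxy)prop-1-en-2-yl]-2-methyl-5-[2-methyl-4-(triisopropylsilyl)but-3-yn-2-yl]oxolane | COCOCC(=C)[C@@]1(C)CC[C@H](O1)C(C)(C)C#C[Si](C(C)C)(C(C)C)C(C)C | intermediate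
10 | (2R,5S)-2-[3-(methoxymethoxy)prop-1-en-2-yl]-2-methyl-5-(2-methylbut-3-yn-2-yl)oxolane | COCOCC(=C)[C@@]1(C)CC[C@H](O1)C(C)(C)C#C | intermediate
11 | Co2(CO)6 complex of the alkyne of 10 | COCOCC(=C)[C@@]1(C)CC[C@H](O1)C(C)(C)C23[Co]4(=C=O)(=C=O)(=C=O)[Co]2(=C=O)(=C=O)(=C=O)[CH]34 | intermediate
12 | ring A/B tricyclic enone: C7 ketone, C5=C6, C8H2, C9 bearing C11H2OMOM anti to the C1–C2 bridge, C3 and C10 as in 3 | O=C1C=C2C(C)(C)[C@@H]3CC[C@@](C)(O3)[C@]2(COCOC)C1 | intermediate
13 | 3-bromopropan-1-ol | OCCCBr | starting material
14 | (3-bromopropoxy)triisopropylsilane | BrCCCO[Si](C(C)C)(C(C)C)C(C)C | intermediate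
15 | 3-methylcyclohex-2-en-1-one | CC1=CC(=O)CCC1 | starting material
16 | [3-(triisopropylsilyloxy)propyl]magnesium bromide | Br[Mg]CCCO[Si](C(C)C)(C(C)C)C(C)C | intermediate
17 | (S)-3-methyl-3-[3-(triisopropylsilyloxy)propyl]cyclohexan-1-one | O=C1C[C@](C)(CCCO[Si](C(C)C)(C(C)C)C(C)C)CCC1 | intermediate
18 | lithium enolate of 17 with the C1=C6 double bond | [Li]OC1=CCC[C@@](C)(CCCO[Si](C(C)C)(C(C)C)C(C)C)C1 | intermediate
19 | trimethylsilyl enol ether of 17 with the C1=C6 double bond, C17 as in 17 | C[Si](C)(C)OC1=CCC[C@@](C)(CCCO[Si](C(C)C)(C(C)C)C(C)C)C1 | intermediate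
20 | 3-methyl-6-oxo-3-[3-(triisopropylsilyloxy)propyl]hexanoic acid, C17 as in 17 | O=CCC[C@@](C)(CCCO[Si](C(C)C)(C(C)C)C(C)C)CC(O)=O | intermediate
21 | methyl 6,6-dimethoxy-3-methyl-3-[3-(triisopropylsilyloxy)propyl]hexanoate, C17 as in 17 | COC(OC)CC[C@@](C)(CCCO[Si](C(C)C)(C(C)C)C(C)C)CC(=O)OC | intermediate
22 | N-methoxy-N-methyl amide of 21 | COC(OC)CC[C@@](C)(CCCO[Si](C(C)C)(C(C)C)C(C)C)CC(=O)N(C)OC | intermediate
23 | 7,7-dimethoxy-1-(methoxymethoxy)-4-methyl-4-[3-(triisopropylsilyloxy)propyl]heptan-2-one, C17 as in 17 | COC(OC)CC[C@@](C)(CCCO[Si](C(C)C)(C(C)C)C(C)C)CC(=O)COCOC | intermediate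
24 | 7,7-dimethoxy-2-[(methoxymethoxy)methyl]-4-methyl-4-[3-(triisopropylsilyloxy)propyl]hept-1-ene, C17 as in 17 | COC(OC)CC[C@@](C)(CCCO[Si](C(C)C)(C(C)C)C(C)C)CC(=C)COCOC | intermediate
25 | 6-[(methoxymethoxy)methyl]-4-methyl-4-[3-(triisopropylsilyloxy)propyl]hept-6-enal, C17 as in 17 | O=CCC[C@@](C)(CCCO[Si](C(C)C)(C(C)C)C(C)C)CC(=C)COCOC | intermediate
26 | lithium dienolate of 12 (O–C7=C8, C5=C6 kept) | [Li]OC=1C=C2C(C)(C)[C@@H]3CC[C@@](C)(O3)[C@]2(COCOC)C=1 | intermediate
27 | aldol adduct of 12 and 25: enone with C8 bonded to the carbinol carbon C14, C8 and C14 as mixtures | O=C1C=C2C(C)(C)[C@@H]3CC[C@@](C)(O3)[C@]2(COCOC)C1C(O)CC[C@@](C)(CCCO[Si](C(C)C)(C(C)C)C(C)C)CC(=C)COCOC | intermediate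
28 | lithium enolate (C6=C7) and lithium alkoxide (C14) formed from 27 | [Li]OC1=C[C@H]2C(C)(C)[C@@H]3CC[C@@](C)(O3)[C@]2(COCOC)C1C(O[Li])CC[C@@](C)(CCCO[Si](C(C)C)(C(C)C)C(C)C)CC(=C)COCOC | intermediate
29 | saturated β-hydroxy ketone: H5 trans to C11, C8 and C14 as mixtures | O=C1C[C@H]2C(C)(C)[C@@H]3CC[C@@](C)(O3)[C@]2(COCOC)C1C(O)CC[C@@](C)(CCCO[Si](C(C)C)(C(C)C)C(C)C)CC(=C)COCOC | intermediate
30 | 1,3-diketone with C7 and C14 carbonyls, C8 as a mixture | O=C1C[C@H]2C(C)(C)[C@@H]3CC[C@@](C)(O3)[C@]2(COCOC)C1C(=O)CC[C@@](C)(CCCO[Si](C(C)C)(C(C)C)C(C)C)CC(=C)COCOC | intermediate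
31 | chelated lithium (Z)-enolate of 30 (O–C14=C8, oxygen syn to C7=O) | C=C(COCOC)C[C@](C)(CCCO[Si](C(C)C)(C(C)C)C(C)C)CC/C(O[Li])=C1/C(=O)C[C@H]2C(C)(C)[C@@H]3CC[C@@](C)(O3)[C@]12COCOC | intermediate
32 | (Z)-enol triflate at C14, triflate syn to the C7 carbonyl | C=C(COCOC)C[C@](C)(CCCO[Si](C(C)C)(C(C)C)C(C)C)CC/C(OS(=O)(=O)C(F)(F)F)=C1/C(=O)C[C@H]2C(C)(C)[C@@H]3CC[C@@](C)(O3)[C@]12COCOC | intermediate
33 | key-step precursor: (E)-alkylidene cyclopentanone, C14 methyl cis to C7=O, tethered 1,1-disubstituted alkene | C=C(COCOC)C[C@](C)(CCCO[Si](C(C)C)(C(C)C)C(C)C)CC/C(C)=C1/C(=O)C[C@H]2C(C)(C)[C@@H]3CC[C@@](C)(O3)[C@]12COCOC | intermediate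
34 | key-step product: ring A/B/D tetracyclic ketone, C13 and C14 quaternary with anti methyls, H8 cis to C10 | CC(C)[Si](OCCC[C@]1(C)CC[C@](C)([C@H]2C(=O)C[C@H]3C(C)(C)[C@@H]4CC[C@@](C)(O4)[C@]23COCOC)[C@@](C)(COCOC)C1)(C(C)C)C(C)C | intermediate
35 | potassium enolate of 34 (C6=C7) | CC(C)[Si](OCCC[C@]1(C)CC[C@](C)([C@H]2C(O[K])=C[C@H]3C(C)(C)[C@@H]4CC[C@@](C)(O4)[C@]23COCOC)[C@@](C)(COCOC)C1)(C(C)C)C(C)C | intermediate
36 | enol triflate of 34 with the C6=C7 double bond | CC(C)[Si](OCCC[C@]1(C)CC[C@](C)([C@H]2C(OS(=O)(=O)C(F)(F)F)=C[C@H]3C(C)(C)[C@@H]4CC[C@@](C)(O4)[C@]23COCOC)[C@@](C)(COCOC)C1)(C(C)C)C(C)C | intermediate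
37 | tetracyclic C6=C7 alkene, bis(methoxymethyl) ether | CC(C)[Si](OCCC[C@]1(C)CC[C@](C)([C@H]2C=C[C@H]3C(C)(C)[C@@H]4CC[C@@](C)(O4)[C@]23COCOC)[C@@](C)(COCOC)C1)(C(C)C)C(C)C | intermediate
38 | tetracyclic diol (C11 and C12 hydroxymethyl groups) | CC(C)[Si](OCCC[C@]1(C)CC[C@](C)([C@H]2C=C[C@H]3C(C)(C)[C@@H]4CC[C@@](C)(O4)[C@]23CO)[C@@](C)(CO)C1)(C(C)C)C(C)C | intermediate
39 | tetracyclic dialdehyde (C11 and C12 formyl groups) | CC(C)[Si](OCCC[C@]1(C)CC[C@](C)([C@H]2C=C[C@H]3C(C)(C)[C@@H]4CC[C@@](C)(O4)[C@]23C=O)[C@@](C)(C=O)C1)(C(C)C)C(C)C | intermediate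
40 | pentacyclic diene (C11=C12 and C6=C7) | CC(C)[Si](OCCC[C@]1(C)CC[C@]2(C)[C@H]3C=C[C@H]4C(C)(C)[C@@H]5CC[C@@](C)(O5)[C@@]43C=C[C@@]2(C)C1)(C(C)C)C(C)C | intermediate
41 | saturated pentacyclic triisopropylsilyl ether | CC(C)[Si](OCCC[C@]1(C)CC[C@]2(C)[C@H]3CC[C@H]4C(C)(C)[C@@H]5CC[C@@](C)(O5)[C@@]43CC[C@@]2(C)C1)(C(C)C)C(C)C | intermediate
42 | pentacyclic primary alcohol (3-hydroxypropyl on C17) | OCCC[C@]1(C)CC[C@]2(C)[C@H]3CC[C@H]4C(C)(C)[C@@H]5CC[C@@](C)(O5)[C@@]43CC[C@@]2(C)C1 | intermediate
43 | pentacyclic aldehyde (3-oxopropyl on C17) | O=CCC[C@]1(C)CC[C@]2(C)[C@H]3CC[C@H]4C(C)(C)[C@@H]5CC[C@@](C)(O5)[C@@]43CC[C@@]2(C)C1 | intermediate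
44 | CNP0284367.1 | CC(C)=CCC[C@]1(C)CC[C@]2(C)[C@H]3CC[C@H]4C(C)(C)[C@@H]5CC[C@@](C)(O5)[C@@]43CC[C@@]2(C)C1 | target

Total step count: 32. Longest linear sequence: 24 steps (steps 1–9 and 18–32, from 1). The chain fragment 25 is made in 8 steps (10–17) and joins at step 18.

Steps least certain to work

Step 23 (key step). The most likely failure is that the tertiary C13 radical is quenched by hydrogen-atom transfer from the iron hydride or the silane before it can close onto the very hindered C14, so that the alkene is simply hydrogenated. Closure through the other chair (C13 epimer) or on the C10 face is the second risk. The fallback generates the same radical without any hydride donor. It sets out from 33: Mukaiyama hydration (Co(acac)2, PhSiH3, O2, i-PrOH), in which oxygen traps the radical faster than it can cyclize, should give the tertiary alcohol F1. Acylation with methyl chlorooxoacetate (Et3N, DMAP) gives the methyl oxalate F2, and CsOH in aqueous THF gives the cesium oxalate F3. Irradiation with blue light and Ir[dF(CF3)ppy]2(dtbbpy)PF6 in DME/DMF/H2O then releases two CO2 and the C13 radical, which closes onto the enone in a redox-neutral Giese cyclization. The route is rejoined at 34.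

Step 21. The process most likely to go wrong is sulfonylation at the ring oxygen on C7 instead of the C14 oxygen, or partial loss of chelate control, which would place the methyl on C7 or cis to C9 after step 22. The fallback avoids the diketone. It sets out from 29: mesylation and elimination (MsCl, Et3N; then DBU) should give the alkylidene ketone F4, expected with the chain syn to the carbonyl because the position next to quaternary C9 is the more crowded. Me2CuLi (Et2O, −78 °C) adds methyl to C14, and the enolate is trapped at C8 with PhSeBr to give the α-phenylselanyl ketone F5. If both reagents enter from the C11 face, as the shielding by C10 suggests, oxidation (H2O2, pyridine) and syn-elimination of the selenoxide toward H14 give the E alkene. The route is rejoined at 33.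

Step 19. The risks are electron-transfer cleavage of the allylic C12–O bond, retro-aldol cleavage of the alkoxide, and incomplete stereocontrol in the protonation of C5. The fallback postpones the reduction until no alkene or allylic ether is left. It sets out from 27: Dess–Martin oxidation gives the acyl enone F6; LiHMDS and the triflimide of step 21 give the enol triflate F7; Me2Zn and Pd(PPh3)4 give the cross-conjugated dienone F8, which keeps C5=C6. Fe(acac)3 and PhSiH3 close ring D onto the exocyclic enone as in step 23 to give the tetracyclic enone F9. Li in NH3 then reduces the remaining enone with the same axial protonation at C5, and the enolate, which is formed regiospecifically toward C6, is trapped with PhNTf2. The route is rejoined at 36.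

Step 28. Two neopentyl aldehydes couple slowly, so the reaction may stop at the pinacol stage or couple between molecules. The fallback closes ring C by metathesis. It sets out from 39: double Wittig methylenation (Ph3P=CH2) gives the divinyl compound F10, and ring-closing metathesis with the second-generation Grubbs catalyst (toluene, 80 °C, high dilution) forms the C11=C12 cyclohexene with loss of ethene. The hindered C6=C7 cyclopentene should not take part. The route is rejoined at 40.

Further compounds

F1 | step 23 | tertiary alcohol from Markovnikov hydration of 33 at C13 (both C13 epimers) | CC(O)(COCOC)C[C@](C)(CCCO[Si](C(C)C)(C(C)C)C(C)C)CC/C(C)=C1/C(=O)C[C@H]2C(C)(C)[C@@H]3CC[C@@](C)(O3)[C@]12COCOC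
F2 | step 23 | methyl oxalate of F1 | COC(=O)C(=O)OC(C)(COCOC)C[C@](C)(CCCO[Si](C(C)C)(C(C)C)C(C)C)CC/C(C)=C1/C(=O)C[C@H]2C(C)(C)[C@@H]3CC[C@@](C)(O3)[C@]12COCOC
F3 | step 23 | cesium oxalate of F1 | [Cs+].[O-]C(=O)C(=O)OC(C)(COCOC)C[C@](C)(CCCO[Si](C(C)C)(C(C)C)C(C)C)CC/C(C)=C1/C(=O)C[C@H]2C(C)(C)[C@@H]3CC[C@@](C)(O3)[C@]12COCOC
F4 | step 21 | (Z)-alkylidene ketone from dehydration of 29 (chain syn to C7=O, H14 syn to C9) | C=C(COCOC)C[C@](C)(CCCO[Si](C(C)C)(C(C)C)C(C)C)CC/C=C1\C(=O)C[C@H]2C(C)(C)[C@@H]3CC[C@@](C)(O3)[C@]12COCOC
F5 | step 21 | α-phenylselanyl ketone (SePh on C8, methyl on C14; C8 and C14 as formed) | C=C(COCOC)C[C@](C)(CCCO[Si](C(C)C)(C(C)C)C(C)C)CCC(C)C1([Se]c2ccccc2)C(=O)C[C@H]2C(C)(C)[C@@H]3CC[C@@](C)(O3)[C@]12COCOC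
F6 | step 19 | acyl enone from oxidation of 27 (C5=C6 kept; C8 as a mixture) | O=C1C=C2C(C)(C)[C@@H]3CC[C@@](C)(O3)[C@]2(COCOC)C1C(=O)CC[C@@](C)(CCCO[Si](C(C)C)(C(C)C)C(C)C)CC(=C)COCOC
F7 | step 19 | (Z)-enol triflate at C14 of F6 (C5=C6 kept) | C=C(COCOC)C[C@](C)(CCCO[Si](C(C)C)(C(C)C)C(C)C)CC/C(OS(=O)(=O)C(F)(F)F)=C1/C(=O)C=C2C(C)(C)[C@@H]3CC[C@@](C)(O3)[C@]12COCOC
F8 | step 19 | cross-conjugated dienone (C5=C6 and E-configured C8=C14) | C=C(COCOC)C[C@](C)(CCCO[Si](C(C)C)(C(C)C)C(C)C)CC/C(C)=C1/C(=O)C=C2C(C)(C)[C@@H]3CC[C@@](C)(O3)[C@]12COCOC
F9 | step 19 | ring A/B/D tetracyclic enone (C5=C6–C7=O; C13 and C14 as in 34) | CC(C)[Si](OCCC[C@]1(C)CC[C@](C)([C@H]2C(=O)C=C3C(C)(C)[C@@H]4CC[C@@](C)(O4)[C@]23COCOC)[C@@](C)(COCOC)C1)(C(C)C)C(C)C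
F10 | step 28 | divinyl compound from double methylenation of 39 | CC(C)[Si](OCCC[C@]1(C)CC[C@](C)([C@H]2C=C[C@H]3C(C)(C)[C@@H]4CC[C@@](C)(O4)[C@]23C=C)[C@@](C)(C=C)C1)(C(C)C)C(C)C
A1 | alternative 1 | pentacyclic ether with ring B 6-methoxy-5-en-7-one | CC(C)=CCC[C@]1(C)CC[C@]2(C)[C@H]3C(=O)C(OC)=C4C(C)(C)[C@@H]5CC[C@@](C)(O5)[C@@]43CC[C@@]2(C)C1
A2 | alternative 2 | ring A/B tricyclic enone with quaternary C9 and tert-butyldimethylsilyloxymethyl arm | O=C1C=C2C(C)(C)[C@@H]3CC[C@@](C)(O3)[C@]2(CO[Si](C)(C)C(C)(C)C)C1
A3 | alternative 3 | ring A/C/D ether-bridged tetracycle with silyloxymethyl arms on C8 and C5 | CC(C)=CCC[C@]1(C)CC[C@]2(C)[C@@H](CO[Si](C)(C)C(C)(C)C)[C@@]3([C@@H](CO[Si](C)(C)C(C)(C)C)C(C)(C)[C@@H]4CC[C@@]3(C)O4)CC[C@@]2(C)C1
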